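**Plan**
- Retrosynthesis first removes a benzyl group placed on O6, then opens ring C at O1–C2 and C2–C3 (C2 is a one-carbon unit from an amide acetal), leaving a 2-hydroxy deoxybenzoin.
- Ring A of that ketone is cut at C5–C6 and C4a–C8a into a 1,3,4-trioxygenated silyl ketene acetal diene (C8a–C8–C7–C6) and a terminal ynone (C5, C4a, C4, the arylmethyl carbon and ring B).
- Enabling feature: ring A carries oxygen on C6, C7 and C8a (O1) and the acyl carbon C4 on C4a. This is the pattern laid down when such a diene adds across an alkynyl ketone and the adduct aromatizes.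
- Forward order: ring B is bought with its three methoxy groups, ring A is built by cycloaddition and aromatization, ring C is closed by C2 insertion and O1–C2 bond formation, and debenzylation ends the route.
- Stereochemistry: the target has no stereocenter; only the regiochemistry of the cycloaddition must be controlled, and the polarization of diene and ynone does this.

Key step: step 6

Remark: the diene and the enaminone are taken as mixtures of double-bond isomers and the cycloadduct as a mixture of diastereomers. Their SMILES carry no descriptors because these elements are lost in the following bond-forming event.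

**Route**

Step 1
Reactants: 1 methyl 4-chloro-3-oxobutanoate (methyl 4-chloroacetoacetate); 2 benzyl alcohol
Product: 3 methyl 4-(benzyloxy)-3-oxobutanoate
Conditions: NaH (2.2 equiv), THF, 0 °C to rt; then 1 M HCl
Reagents that add atoms: none
Why: Williamson-type SN2 displacement of the α-chloro ketone chloride by sodium benzyloxide, with the second equivalent of NaH holding the β-keto ester as its enolate so that the ester is shielded from transesterification.

Step 2
Reactants: 3 methyl 4-(benzyloxy)-3-oxobutanoate
Product: 5 methyl (2E)-4-(benzyloxy)-3-methoxybut-2-enoate, via dimethyl ketal 4 (not isolated)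
Conditions: HC(OMe)3, cat. H2SO4, MeOH, rt; then cat. TsOH, 130 °C, reduced pressure
Reagents that add atoms: trimethyl orthoformate, COC(OC)OC
Why: Acid-catalysed ketalization by the orthoformate followed by thermal loss of methanol (enol ether formation) should give the conjugated E isomer with methoxy trans to the ester, as it does for simple acetoacetates.

Step 3
Reactants: 5 methyl (2E)-4-(benzyloxy)-3-methoxybut-2-enoate
Product: 7 4-(benzyloxy)-1,3-dimethoxy-1-(trimethylsilyloxy)buta-1,3-diene, via lithium dienolate 6 (not isolated)
Conditions: LiN(iPr)2, THF, −78 °C; Me3SiCl, −78 °C to rt; non-aqueous work-up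
Reagents that add atoms: chlorotrimethylsilane, C[Si](C)(C)Cl
Why: Kinetic γ-deprotonation of the β-methoxy enoate (the CH2 lies cis to the ester in the E isomer) gives the extended dienolate, which the silyl chloride traps on oxygen, the standard silyl ketene acetal formation used for 1,3-dialkoxy-1-silyloxybutadienes.

Step 4
Reactants: 8 (2,4,5-trimethoxyphenyl)acetic acid
Product: 10 N-methoxy-N-methyl-2-(2,4,5-trimethoxyphenyl)acetamide, via acyl imidazole 9 (not isolated)
Conditions: CDI, CH2Cl2, rt; then MeNHOMe·HCl, rt
Reagents that add atoms: N,O-dimethylhydroxylamine hydrochloride, CNOC.Cl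
Why: Amide coupling through the acyl imidazole (Weinreb amide synthesis): carbonyldiimidazole activates the acid with loss of CO2 and the hydroxylamine then displaces imidazole.

Step 5
Reactants: 10 N-methoxy-N-methyl-2-(2,4,5-trimethoxyphenyl)acetamide; 11 ethynylmagnesium bromide
Product: 13 1-(2,4,5-trimethoxyphenyl)but-3-yn-2-one, via magnesium hemiaminal 12 (not isolated)
Conditions: THF, 0 °C; inverse quench into cold 1 M HCl
Reagents that add atoms: none
Why: Weinreb ketone synthesis, in which the chelated magnesium hemiaminal resists a second addition and collapses only in the acidic inverse quench, which also protonates the released amine before it can add to the ynone.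

Step 6
Reactants: 7 4-(benzyloxy)-1,3-dimethoxy-1-(trimethylsilyloxy)buta-1,3-diene; 13 1-(2,4,5-trimethoxyphenyl)but-3-yn-2-one
Product: 15 1-[5-(benzyloxy)-2-hydroxy-4-methoxyphenyl]-2-(2,4,5-trimethoxyphenyl)ethanone, via cyclohexadiene cycloadduct 14 (not isolated)
Conditions: toluene, 0 °C to 40 °C; then 1 M HCl, THF, rt
Reagents that add atoms: none
Why: The electron-rich diene 7 and the electron-poor ynone 13 should combine in a polarized, asynchronous (4+2) cycloaddition (Diels–Alder reaction; at the stepwise limit a Mukaiyama–Michael addition followed by closure of the allenolate onto the silyloxy(methoxy)carbenium ion) to give the cyclohexa-1,4-diene 14, after which aqueous acid cleaves the mixed silyl methyl ketal at the future C8a to a 4-benzyloxycyclohexa-2,5-dienone that tautomerizes to the phenol. The closest known reaction type is the benzannulation of 1-alkoxy-1-silyloxy-3-alkoxybutadienes with acetylenic ketones and esters, which gives ortho-acyl phenols after loss of alcohol and silyl group. Ring A is closed by intermolecular (4+2) annulation, its carbons coming from C1–C4 of the diene (C8a, C8, C7, C6) and the two alkyne carbons (C5, C4a), with C5–C6 and C4a–C8a as the new bonds. No stereocenter remains, since the two sp3 centers of 14 are erased on aromatization. The step needs one regiochemistry, benzyloxy-bearing diene terminus to the alkyne CH and ketal terminus to the acyl-bearing alkyne carbon; matched polarization secures it, because the ketene acetal oxygens and the C3 methoxy group make C4 the nucleophilic terminus while the carbonyl makes the terminal alkyne carbon the electrophilic one, and no Lewis acid is present to divert the diene to the ketone carbonyl. The acyl group thus ends up ortho to the new hydroxyl, whose hydrogen bond to the ketone favors the phenol and prepares the pyranone closure.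

Step 7
Reactants: 15 1-[5-(benzyloxy)-2-hydroxy-4-methoxyphenyl]-2-(2,4,5-trimethoxyphenyl)ethanone
Product: 17 6-(benzyloxy)-7-methoxy-3-(2,4,5-trimethoxyphenyl)-4H-chromen-4-one, via enaminone 16 (not isolated)
Conditions: Me2NCH(OMe)2, toluene, 90 °C; then AcOH, 60 °C
Reagents that add atoms: N,N-dimethylformamide dimethyl acetal, COC(OC)N(C)C
Why: Condensation of the activated methylene with the amide acetal gives the enaminone, and 6-endo-trig oxa-Michael addition of the phenol with elimination of dimethylamine closes ring C, the standard deoxybenzoin route to isoflavones.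

Step 8
Reactants: 17 6-(benzyloxy)-7-methoxy-3-(2,4,5-trimethoxyphenyl)-4H-chromen-4-one
Product: 18 6-hydroxy-7-methoxy-3-(2,4,5-trimethoxyphenyl)-4H-chromen-4-one
Conditions: H2 (1 atm), 10% Pd/C, EtOAc–MeOH, rt
Reagents that add atoms: none
Why: Catalytic hydrogenolysis of the benzyl aryl ether at ambient pressure should leave the methyl ethers and the chromone double bond untouched if the reaction is stopped at full conversion.

**Compound list**

1 | methyl 4-chloro-3-oxobutanoate | COC(=O)CC(=O)CCl | starting material
2 | benzyl alcohol | OCc1ccccc1 | starting material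
3 | methyl 4-(benzyloxy)-3-oxobutanoate | COC(=O)CC(=O)COCc1ccccc1 | intermediate
4 | methyl 4-(benzyloxy)-3,3-dimethoxybutanoate (dimethyl ketal, not isolated) | COC(=O)CC(OC)(OC)COCc1ccccc1 | intermediate
5 | methyl (2E)-4-(benzyloxy)-3-methoxybut-2-enoate | CO/C(COCc1ccccc1)=C/C(=O)OC | intermediate
6 | lithium 4-(benzyloxy)-1,3-dimethoxybuta-1,3-dien-1-olate (lithium dienolate, not isolated) | [Li+].COC([O-])=CC(OC)=COCc1ccccc1 | intermediate
7 | 4-(benzyloxy)-1,3-dimethoxy-1-(trimethylsilyloxy)buta-1,3-diene (mixture of double-bond isomers) | COC(O[Si](C)(C)C)=CC(OC)=COCc1ccccc1 | intermediate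
8 | (2,4,5-trimethoxyphenyl)acetic acid | OC(=O)Cc1cc(OC)c(OC)cc1OC | starting material
9 | 1-(1H-imidazol-1-yl)-2-(2,4,5-trimethoxyphenyl)ethanone (acyl imidazole, not isolated) | O=C(Cc1cc(OC)c(OC)cc1OC)n1ccnc1 | intermediate
10 | N-methoxy-N-methyl-2-(2,4,5-trimethoxyphenyl)acetamide | CON(C)C(=O)Cc1cc(OC)c(OC)cc1OC | intermediate
11 | ethynylmagnesium bromide | C#C[Mg]Br | starting material
12 | bromomagnesium 2-[methoxy(methyl)amino]-1-(2,4,5-trimethoxyphenyl)but-3-yn-2-olate (magnesium hemiaminal, not isolated) | C#CC(O[Mg]Br)(Cc1cc(OC)c(OC)cc1OC)N(C)OC | intermediate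
13 | 1-(2,4,5-trimethoxyphenyl)but-3-yn-2-one | C#CC(=O)Cc1cc(OC)c(OC)cc1OC | intermediate
14 | 1-[3-(benzyloxy)-4,6-dimethoxy-6-(trimethylsilyloxy)cyclohexa-1,4-dien-1-yl]-2-(2,4,5-trimethoxyphenyl)ethanone (cyclohexadiene cycloadduct, mixture of diastereomers, not isolated) | COC1(O[Si](C)(C)C)C=C(OC)C(OCc2ccccc2)C=C1C(=O)Cc1cc(OC)c(OC)cc1OC | intermediate
15 | 1-[5-(benzyloxy)-2-hydroxy-4-methoxyphenyl]-2-(2,4,5-trimethoxyphenyl)ethanone | COc1cc(O)c(C(=O)Cc2cc(OC)c(OC)cc2OC)cc1OCc1ccccc1 | intermediate
16 | 1-[5-(benzyloxy)-2-hydroxy-4-methoxyphenyl]-3-(dimethylamino)-2-(2,4,5-trimethoxyphenyl)prop-2-en-1-one (enaminone, either geometry, not isolated) | COc1cc(O)c(C(=O)C(=CN(C)C)c2cc(OC)c(OC)cc2OC)cc1OCc1ccccc1 | intermediate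
17 | 6-(benzyloxy)-7-methoxy-3-(2,4,5-trimethoxyphenyl)-4H-chromen-4-one | COc1cc2occ(-c3cc(OC)c(OC)cc3OC)c(=O)c2cc1OCc1ccccc1 | intermediate
18 | 6-hydroxy-7-methoxy-3-(2,4,5-trimethoxyphenyl)-4H-chromen-4-one | COc1cc2occ(-c3cc(OC)c(OC)cc3OC)c(=O)c2cc1O | target

**Step count**

Total steps: 8. Longest linear sequence: 6 steps (steps 1, 2, 3, 6, 7, 8).

**Steps most likely to fail**

Step 6. The cycloaddition may stop at the open-chain conjugate adduct, or the ynone may oligomerize before the diene adds. The mixed ketal may also collapse with loss of silanol instead of methanol, which would leave a methyl ether where the free phenol is needed. The fallback sets out from 8 and returns at 15 without a cycloaddition. Friedel–Crafts acylation of 2-methoxybenzene-1,4-diol with acid 8 in BF3·OEt2 at 80 °C should take place ortho to the 4-hydroxyl and para to the methoxy group, giving 1-(2,5-dihydroxy-4-methoxyphenyl)-2-(2,4,5-trimethoxyphenyl)ethanone F1. The hydroxyl ortho to the ketone is tied up in a hydrogen bond, so benzyl bromide with K2CO3 in acetone should alkylate only the 5-hydroxyl and deliver 15.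

Step 3. The γ-deprotonation may be incomplete, silylation may occur on carbon, or the ketene acetal may hydrolyze during isolation. The fallback sets out from 3 and returns at 15 through a more easily made bis-silyl diene. Me3SiCl and Et3N convert 3 into methyl 4-(benzyloxy)-3-(trimethylsilyloxy)but-2-enoate F2, and LiN(iPr)2 followed by Me3SiCl at −78 °C gives 4-(benzyloxy)-1-methoxy-1,3-bis(trimethylsilyloxy)buta-1,3-diene F3. Cycloaddition of F3 with 13 in toluene gives 1-[3-(benzyloxy)-6-methoxy-4,6-bis(trimethylsilyloxy)cyclohexa-1,4-dien-1-yl]-2-(2,4,5-trimethoxyphenyl)ethanone F4. Dilute HCl turns F4 into 1-[5-(benzyloxy)-2,4-dihydroxyphenyl]-2-(2,4,5-trimethoxyphenyl)ethanone F5. One equivalent of MeI with K2CO3 in acetone should methylate only the non-chelated 4-hydroxyl and give 15.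

Step 5. The Grignard reagent may enolize the benzylic amide instead of adding, or the liberated hydroxylamine may add to the ynone during work-up. The fallback sets out from 10 and returns at 13 by changing the oxidation level. Reduction of 10 with iBu2AlH in THF at −78 °C gives (2,4,5-trimethoxyphenyl)acetaldehyde F6. Addition of 11 at −78 °C gives racemic 1-(2,4,5-trimethoxyphenyl)but-3-yn-2-ol F7. Oxidation with Dess–Martin periodinane in buffered CH2Cl2 then gives 13 under non-basic conditions.

**Further compounds**

F1 | step 6 | 1-(2,5-dihydroxy-4-methoxyphenyl)-2-(2,4,5-trimethoxyphenyl)ethanone | COc1cc(O)c(C(=O)Cc2cc(OC)c(OC)cc2OC)cc1O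
F2 | step 3 | methyl 4-(benzyloxy)-3-(trimethylsilyloxy)but-2-enoate | COC(=O)C=C(COCc1ccccc1)O[Si](C)(C)C
F3 | step 3 | 4-(benzyloxy)-1-methoxy-1,3-bis(trimethylsilyloxy)buta-1,3-diene | COC(O[Si](C)(C)C)=CC(O[Si](C)(C)C)=COCc1ccccc1
F4 | step 3 | 1-[3-(benzyloxy)-6-methoxy-4,6-bis(trimethylsilyloxy)cyclohexa-1,4-dien-1-yl]-2-(2,4,5-trimethoxyphenyl)ethanone | COC1(O[Si](C)(C)C)C=C(O[Si](C)(C)C)C(OCc2ccccc2)C=C1C(=O)Cc1cc(OC)c(OC)cc1OC
F5 | step 3 | 1-[5-(benzyloxy)-2,4-dihydroxyphenyl]-2-(2,4,5-trimethoxyphenyl)ethanone | Oc1cc(O)c(C(=O)Cc2cc(OC)c(OC)cc2OC)cc1OCc1ccccc1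
F6 | step 5 | (2,4,5-trimethoxyphenyl)acetaldehyde | O=CCc1cc(OC)c(OC)cc1OC
F7 | step 5 | 1-(2,4,5-trimethoxyphenyl)but-3-yn-2-ol (racemic) | C#CC(O)Cc1cc(OC)c(OC)cc1OC
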